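**Retrosynthetic overview**
- Target 29 ⇐ 28 (loss of the C6 silyl ether) ⇐ aldehyde 27 by one cascade: Prins closure of ring C (C9–C11) and 1,2-shift of C6 from C7 to C8. The shift contracts the six-membered ring B (C5–C6–C7–C8–C9–C10) to the cyclopentane (C5, C6, C8, C9, C10) and turns the C7 ketal into the C7 lactone.
- Enabling feature: C20–OH on C10 stands 1,4 to the C7 carbonyl across ring B. C7 can therefore be held as a bridged mixed ketal (C7–O–C20, an oxabicyclo[2.2.2]octene) that puts two oxygen donors on the migration origin and fixes the C6–C7 bond close to the axis of the p orbital that develops at C8 of the C8=C9 alkene.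
- 27 ⇐ trans-fused A/B enone 17 (ring B closed by aldol condensation, C8=C9) ⇐ diketo aldehyde 16 ⇐ Mukaiyama–Michael union (C5–C6) of ring A enone 4 with enol silane 10, cut from (S)-limonene (brings C6–C8, C11–C17 and the C13 centre).
- Order of ring formation: ring A (bought as 1) → six-membered ring B (step 13) → ring C, cyclopentane and lactone together (step 21).

Key step: step 21

Remark: atoms carry ent-kaurane numbers (C1–C14 and C20 in the ring system, C15–C17 in the acrylate); α is the face of rings A/B on which C20 lies, β the other face; the ligand antipode in step 7 is to be chosen from the square-planar chelate model.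

**Route**

Step 1
Reactants: 1 4,4-dimethylcyclohexanone
Product: 2 methyl 5,5-dimethyl-2-oxocyclohexane-1-carboxylate
Conditions: NaH, (MeO)2CO, THF, reflux; then aq. HCl
Reagents that add atoms: dimethyl carbonate, COC(=O)OC
Why: Claisen-type C-acylation of the sodium enolate by dimethyl carbonate, pulled forward by deprotonation of the β-keto ester; the single stereocentre is enolisable and of no consequence.

Step 2
Reactants: 2 methyl 5,5-dimethyl-2-oxocyclohexane-1-carboxylate
Product: 4 methyl 3,3-dimethyl-6-oxocyclohex-1-ene-1-carboxylate, via selenide 3 (not isolated)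
Conditions: PhSeCl, pyridine, DCM, 0 °C; then H2O2 (30 %), 0 °C → rt
Reagents that add atoms: none
Why: α-Selenenylation of the β-keto ester and oxidation to the selenoxide, whose syn-elimination can only run toward C5 (the sole β-hydrogens) and so should give the doubly activated C10=C5 enone.

Step 3
Reactants: 5 (S)-limonene
Product: 7 (3S)-6-oxo-3-(prop-1-en-2-yl)heptanal, via limonene 1,2-oxide 6 (not isolated)
Conditions: mCPBA (1.0 equiv), DCM, 0 °C; then H5IO6, THF/H2O, 0 °C → rt
Reagents that add atoms: 3-chloroperbenzoic acid, OOC(=O)c1cccc(Cl)c1; water, O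
Why: The peracid epoxidises the more electron-rich trisubstituted ring alkene in preference to the isopropenyl group and periodic acid opens the epoxide to the glycol and cleaves it (epoxidation then glycol cleavage), which unravels the ring into C6–C8 and C11–C14 without touching the C13 stereocentre.

Step 4
Reactants: 7 (3S)-6-oxo-3-(prop-1-en-2-yl)heptanal
Product: 8 (5S)-7-hydroxy-5-(prop-1-en-2-yl)heptan-2-one
Conditions: NaBH(OAc)3, AcOH (cat.), DCM, rt
Reagents that add atoms: none
Why: NaBH(OAc)3 is a mild hydride donor that reduces aldehydes but leaves the methyl ketone alone (chemoselective carbonyl reduction).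

Step 5
Reactants: 8 (5S)-7-hydroxy-5-(prop-1-en-2-yl)heptan-2-one
Product: 9 (5S)-7-(tert-butyldimethylsilyloxy)-5-(prop-1-en-2-yl)heptan-2-one
Conditions: TBSCl, imidazole, DMF, rt
Reagents that add atoms: tert-butyldimethylsilyl chloride, CC(C)(C)[Si](C)(C)Cl
Why: Standard silyl ether formation masks the C11 hydroxyl through the basic, reducing and oxidising steps that follow.

Step 6
Reactants: 9 (5S)-7-(tert-butyldimethylsilyloxy)-5-(prop-1-en-2-yl)heptan-2-one
Product: 10 (5S)-7-(tert-butyldimethylsilyloxy)-5-(prop-1-en-2-yl)-2-(trimethylsilyloxy)hept-1-ene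
Conditions: LiN(i-Pr)2, THF, −78 °C; then Me3SiCl, Et3N, −78 → 0 °C
Reagents that add atoms: chlorotrimethylsilane, C[Si](C)(C)Cl
Why: Kinetic deprotonation with the bulky lithium amide at −78 °C takes the methyl (C6) proton rather than a C8 proton and O-silylation traps the terminal enolate (regioselective enol silane formation).

Step 7
Reactants: 4 methyl 3,3-dimethyl-6-oxocyclohex-1-ene-1-carboxylate; 10 (5S)-7-(tert-butyldimethylsilyloxy)-5-(prop-1-en-2-yl)-2-(trimethylsilyloxy)hept-1-ene
Product: 11 methyl (6S)-6-[(5S)-7-(tert-butyldimethylsilyloxy)-2-oxo-5-(prop-1-en-2-yl)heptyl]-5,5-dimethyl-2-oxocyclohexane-1-carboxylate (5β-H; ester-bearing carbon enolisable)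
Conditions: Cu(OTf)2 (10 mol %), t-Bu-box (11 mol %, with the enantiomer chosen for the 5β-H adduct), (CF3)2CHOH (1.2 equiv), 4 Å MS, DCM, −78 → −20 °C
Reagents that add atoms: none
Why: Mukaiyama–Michael addition of the enol silane to the 2-carbomethoxy enone bound as a bidentate chelate to the chiral Cu(OTf)2–bis(oxazoline) Lewis acid, in which the ligand should screen the β face of C5 so that C6 adds from the α face (5β-H) while the remote C13 centre has no say; the fluorinated alcohol takes the silyl group and turns the catalyst over.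

Step 8
Reactants: 11 Mukaiyama–Michael adduct
Product: 12 methyl (1S,6R)-1-(benzyloxymethyl)-6-[(5S)-7-(tert-butyldimethylsilyloxy)-2-oxo-5-(prop-1-en-2-yl)heptyl]-5,5-dimethyl-2-oxocyclohexane-1-carboxylate (10α-CO2Me, 10β-CH2OBn, 5β-H)
Conditions: NaH, THF, 0 °C; then BnOCH2Cl, 0 °C → rt
Reagents that add atoms: benzyl chloromethyl ether, ClCOCc1ccccc1
Why: C-Alkylation of the chelated sodium enolate of the β-keto ester should occur anti to the bulky C5 side chain, so the benzyloxymethyl group (C9) enters on the β face and the ester (C20) stays α, which sets the quaternary centre C10.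

Step 9
Reactants: 12 alkylated keto ester
Product: 13 triol (C1–OH and C7–OH as epimer mixtures, 10α-CH2OH, 10β-CH2OBn, 5β-H, 11-OTBS, 13S)
Conditions: LiAlH4, THF, 0 °C → rt; then H2O, aq. NaOH
Reagents that add atoms: none
Why: LiAlH4 reduces the ester to the C20 carbinol and both ketones in one operation; the configurations of the C1 and C7 carbinols do not matter because both are oxidised again in step 12.

Step 10
Reactants: 13 triol
Product: 14 C20 silyl ether diol (10α-CH2OTBS)
Conditions: TBSCl (1.05 equiv), imidazole, DCM, −20 → 0 °C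
Reagents that add atoms: tert-butyldimethylsilyl chloride, CC(C)(C)[Si](C)(C)Cl
Why: Silylation of the only primary hydroxyl (C20) should be much faster than that of the two secondary ones at low temperature (chemoselective silyl ether formation).

Step 11
Reactants: 14 C20 silyl ether diol
Product: 15 triol with free C9–OH (10β-CH2OH, 10α-CH2OTBS)
Conditions: Na, NH3(l), THF, −78 °C; then NH4Cl
Reagents that add atoms: none
Why: Dissolving-metal (Birch-type) cleavage removes the benzyl group while the silyl ethers and the isolated isopropenyl alkene, which forbids catalytic hydrogenolysis, are left intact.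

Step 12
Reactants: 15 triol
Product: 16 diketo aldehyde (C1 and C7 ketones, 10β-CHO, 10α-CH2OTBS, 5β-H)
Conditions: Dess–Martin periodinane (4.5 equiv), NaHCO3, DCM, 0 °C → rt
Reagents that add atoms: none
Why: Dess–Martin oxidation under buffered, non-nucleophilic conditions takes both secondary carbinols to ketones and the neopentylic C9 carbinol to the non-enolisable aldehyde without deformylation of the resulting β-keto aldehyde.

Step 13
Reactants: 16 diketo aldehyde
Product: 17 trans-fused bicyclic enone (ring A C1 ketone; ring B Δ8(9)-en-7-one; 10α-CH2OTBS; 5β-H; C8 carries CH2–CH(isopropenyl)–CH2CH2OTBS, 13S)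
Conditions: pyrrolidine (0.2 equiv), AcOH (0.2 equiv), 4 Å MS, PhMe, 50 °C
Reagents that add atoms: none
Why: Amine-catalysed intramolecular aldol (Mannich-type) condensation: of the six-ring closures open to the tricarbonyl compound, attack of the C8 enamine on the C9 aldehyde should be by far the fastest because the aldehyde is much more electrophilic than the hindered C1 and C7 ketones, and loss of water to the conjugated C8=C9 enone makes this closure irreversible, while the trans relation of C6 and C9 on ring A set in step 8 makes the A/B fusion trans.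

Step 14
Reactants: 17 bicyclic enone ketone
Product: 18 1α-alcohol
Conditions: NaBH4 (0.5 equiv), MeOH/DCM (1:1), −78 °C
Reagents that add atoms: none
Why: At −78 °C borohydride should reduce the saturated C1 ketone far faster than the conjugated α-substituted C7 enone and add axially from the β face, away from the axial C20 group on the neighbouring C10, to give the equatorial 1α-alcohol (chemo- and stereoselective ketone reduction).

Step 15
Reactants: 18 1α-alcohol
Product: 19 1α-acetate
Conditions: Ac2O, pyridine, DMAP (cat.), DCM, rt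
Reagents that add atoms: acetic anhydride, CC(=O)OC(C)=O
Why: Acylation of the only free hydroxyl installs the C1 acetate of the target before any other hydroxyl is unmasked.

Step 16
Reactants: 19 1α-acetate
Product: 21 6β-silyloxy enone (1α-OAc; 6β-OTBS; Δ8(9)-en-7-one), via silyl dienol ether 20 (not isolated)
Conditions: TBSOTf, Et3N, DCM, −78 → 0 °C; then mCPBA (1.0 equiv), NaHCO3, DCM, −20 °C
Reagents that add atoms: tert-butyldimethylsilyl trifluoromethanesulfonate, CC(C)(C)[Si](C)(C)OS(=O)(=O)C(F)(F)F; 3-chloroperbenzoic acid, OOC(=O)c1cccc(Cl)c1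
Why: Rubottom oxidation: soft enolisation can only take place toward C6 because C10 bears no hydrogen, the electron-rich silyl enol ether is epoxidised in preference to the other alkenes and from the β face, opposite to the axial C20 group that stands 1,3 to C6, and silyl migration should give the 6β-silyloxy ketone.

Step 17
Reactants: 21 6β-silyloxy enone
Product: 22 C15 allylic alcohol (C13–C(=CH2)CH2OH)
Conditions: SeO2 (0.5 equiv), t-BuOOH, DCM, rt
Reagents that add atoms: tert-butyl hydroperoxide, CC(C)(C)OO
Why: SeO2-catalysed allylic oxidation (ene reaction followed by [2,3]-sigmatropic shift) should attack the only electron-rich alkene, the isopropenyl group, at its methyl group rather than at the tertiary C13–H, and leave the electron-poor enone alone.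

Step 18
Reactants: 22 C15 allylic alcohol
Product: 25 methyl acrylate (C13–C(=CH2)CO2Me), via enal 23 (not isolated), via acrylic acid 24 (not isolated)
Conditions: MnO2, DCM, rt; then NaClO2, NaH2PO4, 2-methyl-2-butene, t-BuOH/H2O, 0 °C; then Me3SiCHN2, MeOH/PhMe, 0 °C
Reagents that add atoms: sodium chlorite, [Na+].[O-]Cl=O; (trimethylsilyl)diazomethane, C[Si](C)(C)C=[N+]=[N-]
Why: MnO2 oxidises only the allylic alcohol, Pinnick oxidation takes the enal to the acid without touching alkenes and Me3SiCHN2 methylates the acid, so the isopropenyl group, which would compete as an ene partner later, is turned into the inert acrylate of the target before the Lewis acid step.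

Step 19
Reactants: 25 methyl acrylate enone
Product: 26 bridged mixed ketal (7-methoxy-7α,20-epoxy; C8=C9; 1α-OAc; 6β-OTBS; C11–OH free)
Conditions: camphorsulfonic acid (0.1 equiv), HC(OMe)3, MeOH, 0 °C → rt; then Et3N
Reagents that add atoms: methanol, CO
Why: Acidic methanol cleaves the two primary silyl ethers but not the hindered secondary one, and the freed C20 hydroxyl, axial on C10 and 1,4 to C7, should close onto the methoxy oxocarbenium ion of the enone to give the bridged mixed ketal (acid-catalysed ketalisation driven by the orthoformate), the C8=C9 bond being unable to migrate because C10 has no hydrogen.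

Step 20
Reactants: 26 bridged mixed ketal alcohol
Product: 27 bridged mixed ketal aldehyde (C11 = CHO)
Conditions: TEMPO (0.1 equiv), PhI(OAc)2, NaHCO3, DCM, rt
Reagents that add atoms: none
Why: Oxoammonium (TEMPO) oxidation of the only free hydroxyl, a primary one, stops at the aldehyde and is mild enough for the ketal.

Step 21
Reactants: 27 bridged mixed ketal aldehyde
Product: 28 6-O-TBS ether of the target (1S,5R,6S,8S,9S,10S,11S,13S)
Conditions: SnCl4 (2 equiv), 2,6-di-tert-butyl-4-methylpyridine, DCM, −78 → −40 °C; then aq. NaHCO3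
Reagents that add atoms: none
Why: Proposed new method: SnCl4 activates the C11 aldehyde, which is attacked by C9 of the C8=C9 alkene in a chair-like Prins closure of ring C; the C8 cation so formed is quenched at once by 1,2-shift of C6 from the ketal carbon C7 to C8 (ring B six → five), and the resulting dialkoxycarbenium ion at C7 loses its methyl group to chloride to give the lactone. The closest known reaction types are the Prins–pinacol cascade of allylic carbinol ethers and the Lewis-acid 1,2-shift of α-halo ketals to esters; new is their union on a bridged mixed ketal. Ring C closes by 6-endo-trig attack through a chair in which the C13 acrylate group and the C11–O–Sn bond are equatorial, the cyclopentane (C5, C6, C8, C9, C10) arises by ring contraction, and the δ-lactone is the former C7–O–C20 bridge (oxabicyclo[2.2.2] becomes oxabicyclo[3.2.1]). C9 and C11 are set by attack on the α face of C9, which is flanked only by the O–C20 bridge while the β face carries H5 and the 6β-silyloxy group, and this is reinforced by the preset (S)-C13 centre, equatorial only in this chair; C8 follows from anti addition (C11 to C9 from α, C6 to C8 from β) and is in any case fixed by the cage. The step needs migration of C6 rather than of the ring oxygen and activation of the aldehyde rather than of the ketal: the bicyclic frame holds the C7–C6 bond close to the axis of the β lobe of the empty p orbital at C8 and the methoxy group in its nodal plane, only the shift of C6 leads to a cation stabilised by two oxygens (participation of the ring oxygen through the α lobe would give a strained oxiranium ion that can only revert), and C7 as a bridgehead cannot ionise by loss of methoxide, so opening of the bridge is the only competing ionisation and is reversible.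

Step 22
Reactants: 28 6-O-TBS ether of the target
Product: 29 CNP0421185.1 (target)
Conditions: HF·pyridine, pyridine, THF, 0 °C → rt
Reagents that add atoms: none
Why: Fluoride cleaves the remaining silyl ether under buffered conditions that leave acetate, acrylate and lactone intact; no stereocentre is touched.

**Compound list**

1 | 4,4-dimethylcyclohexanone | CC1(C)CCC(=O)CC1 | starting material
2 | methyl 5,5-dimethyl-2-oxocyclohexane-1-carboxylate (racemic, keto–enol mixture) | COC(=O)C1CC(C)(C)CCC1=O | intermediate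
3 | methyl 5,5-dimethyl-2-oxo-1-(phenylselanyl)cyclohexane-1-carboxylate | COC(=O)C1([Se]c2ccccc2)CC(C)(C)CCC1=O | intermediate
4 | methyl 3,3-dimethyl-6-oxocyclohex-1-ene-1-carboxylate | COC(=O)C1=CC(C)(C)CCC1=O | intermediate
5 | (S)-(−)-limonene | CC1=CC[C@H](CC1)C(C)=C | starting material
6 | (4S)-limonene 1,2-oxide (both epoxide epimers) | CC12OC1C[C@H](CC2)C(C)=C | intermediate
7 | (3S)-6-oxo-3-(prop-1-en-2-yl)heptanal | CC(=O)CC[C@@H](CC=O)C(C)=C | intermediate
8 | (5S)-7-hydroxy-5-(prop-1-en-2-yl)heptan-2-one | CC(=O)CC[C@@H](CCO)C(C)=C | intermediate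
9 | (5S)-7-(tert-butyldimethylsilyloxy)-5-(prop-1-en-2-yl)heptan-2-one | CC(=O)CC[C@@H](CCO[Si](C)(C)C(C)(C)C)C(C)=C | intermediate
10 | (5S)-7-(tert-butyldimethylsilyloxy)-5-(prop-1-en-2-yl)-2-(trimethylsilyloxy)hept-1-ene | C=C(O[Si](C)(C)C)CC[C@@H](CCO[Si](C)(C)C(C)(C)C)C(C)=C | intermediate
11 | methyl (6S)-6-[(5S)-7-(tert-butyldimethylsilyloxy)-2-oxo-5-(prop-1-en-2-yl)heptyl]-5,5-dimethyl-2-oxocyclohexane-1-carboxylate (5β-H) | COC(=O)C1C(=O)CCC(C)(C)[C@H]1CC(=O)CC[C@@H](CCO[Si](C)(C)C(C)(C)C)C(C)=C | intermediate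
12 | methyl (1S,6R)-1-(benzyloxymethyl)-6-[(5S)-7-(tert-butyldimethylsilyloxy)-2-oxo-5-(prop-1-en-2-yl)heptyl]-5,5-dimethyl-2-oxocyclohexane-1-carboxylate (10α-CO2Me, 10β-CH2OBn, 5β-H) | COC(=O)[C@@]1(COCc2ccccc2)C(=O)CCC(C)(C)[C@H]1CC(=O)CC[C@@H](CCO[Si](C)(C)C(C)(C)C)C(C)=C | intermediate
13 | triol: ring A with C1–OH (both epimers), 10α-CH2OH, 10β-CH2OBn, 5β-H; chain C6H2–C7H(OH)(both epimers)–C8H2–C14H2–C13H(isopropenyl)–C12H2–C11H2OTBS, 13S | OC[C@@]1(COCc2ccccc2)C(O)CCC(C)(C)[C@H]1CC(O)CC[C@@H](CCO[Si](C)(C)C(C)(C)C)C(C)=C | intermediate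
14 | 13 with the C20 hydroxyl as TBS ether | CC(C)(C)[Si](C)(C)OC[C@@]1(COCc2ccccc2)C(O)CCC(C)(C)[C@H]1CC(O)CC[C@@H](CCO[Si](C)(C)C(C)(C)C)C(C)=C | intermediate
15 | 14 without the benzyl group (10β-CH2OH) | CC(C)(C)[Si](C)(C)OC[C@@]1(CO)C(O)CCC(C)(C)[C@H]1CC(O)CC[C@@H](CCO[Si](C)(C)C(C)(C)C)C(C)=C | intermediate
16 | diketo aldehyde: C1 and C7 ketones, 10β-CHO (C9), 10α-CH2OTBS, 5β-H, 11-OTBS, 13S | CC(C)(C)[Si](C)(C)OC[C@@]1(C=O)C(=O)CCC(C)(C)[C@H]1CC(=O)CC[C@@H](CCO[Si](C)(C)C(C)(C)C)C(C)=C | intermediate
17 | trans-fused bicyclic enone: ring A C1 ketone, ring B Δ8(9)-en-7-one, 10α-CH2OTBS, 5β-H; C8 carries CH2–CH(isopropenyl)–CH2CH2OTBS (13S) | CC(C)(C)[Si](C)(C)OC[C@]12C=C(C[C@@H](CCO[Si](C)(C)C(C)(C)C)C(C)=C)C(=O)C[C@@H]1C(C)(C)CCC2=O | intermediate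
18 | 1α-alcohol of 17 | CC(C)(C)[Si](C)(C)OC[C@]12C=C(C[C@@H](CCO[Si](C)(C)C(C)(C)C)C(C)=C)C(=O)C[C@@H]1C(C)(C)CC[C@@H]2O | intermediate
19 | 1α-acetate of 18 | CC(C)(C)[Si](C)(C)OC[C@]12C=C(C[C@@H](CCO[Si](C)(C)C(C)(C)C)C(C)=C)C(=O)C[C@@H]1C(C)(C)CC[C@@H]2OC(C)=O | intermediate
20 | TBS dienol ether of 19 (7-silyloxy-6,8(9)-diene) | CC(C)(C)[Si](C)(C)OC[C@]12C=C(C[C@@H](CCO[Si](C)(C)C(C)(C)C)C(C)=C)C(O[Si](C)(C)C(C)(C)C)=C[C@@H]1C(C)(C)CC[C@@H]2OC(C)=O | intermediate
21 | 6β-(tert-butyldimethylsilyloxy) enone (1α-OAc, Δ8(9)-en-7-one) | CC(C)(C)[Si](C)(C)OC[C@]12C=C(C[C@@H](CCO[Si](C)(C)C(C)(C)C)C(C)=C)C(=O)[C@@H](O[Si](C)(C)C(C)(C)C)[C@@H]1C(C)(C)CC[C@@H]2OC(C)=O | intermediate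
22 | 21 with C13–C(=CH2)CH2OH (C15 allylic alcohol) | CC(C)(C)[Si](C)(C)OC[C@]12C=C(C[C@@H](CCO[Si](C)(C)C(C)(C)C)C(=C)CO)C(=O)[C@@H](O[Si](C)(C)C(C)(C)C)[C@@H]1C(C)(C)CC[C@@H]2OC(C)=O | intermediate
23 | C15 enal (C13–C(=CH2)CHO) | CC(C)(C)[Si](C)(C)OC[C@]12C=C(C[C@@H](CCO[Si](C)(C)C(C)(C)C)C(=C)C=O)C(=O)[C@@H](O[Si](C)(C)C(C)(C)C)[C@@H]1C(C)(C)CC[C@@H]2OC(C)=O | intermediate
24 | C15 acrylic acid (C13–C(=CH2)CO2H) | CC(C)(C)[Si](C)(C)OC[C@]12C=C(C[C@@H](CCO[Si](C)(C)C(C)(C)C)C(=C)C(=O)O)C(=O)[C@@H](O[Si](C)(C)C(C)(C)C)[C@@H]1C(C)(C)CC[C@@H]2OC(C)=O | intermediate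
25 | methyl acrylate enone (C13–C(=CH2)CO2Me; 1α-OAc; 6β-OTBS; 11-OTBS; 20-OTBS) | CC(C)(C)[Si](C)(C)OC[C@]12C=C(C[C@@H](CCO[Si](C)(C)C(C)(C)C)C(=C)C(=O)OC)C(=O)[C@@H](O[Si](C)(C)C(C)(C)C)[C@@H]1C(C)(C)CC[C@@H]2OC(C)=O | intermediate
26 | bridged mixed ketal: 7-methoxy-7α,20-epoxy (oxabicyclo[2.2.2]octene with C8=C9), 1α-OAc, 6β-OTBS, 5β-H; C8 carries CH2–CH[C(=CH2)CO2Me]–CH2CH2OH (13S) | C=C(C(=O)OC)[C@H](CCO)CC1=C[C@@]23CO[C@]1(OC)[C@@H](O[Si](C)(C)C(C)(C)C)[C@@H]2C(C)(C)CC[C@@H]3OC(C)=O | intermediate
27 | aldehyde of 26 (C11 = CHO) | C=C(C(=O)OC)[C@H](CC=O)CC1=C[C@@]23CO[C@]1(OC)[C@@H](O[Si](C)(C)C(C)(C)C)[C@@H]2C(C)(C)CC[C@@H]3OC(C)=O | intermediate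
28 | 6-O-TBS ether of the target (1S,5R,6S,8S,9S,10S,11S,13S) | C=C(C(=O)OC)[C@@H]1C[C@H](O)[C@@H]2[C@]3(C1)C(=O)OC[C@]21[C@@H](OC(C)=O)CCC(C)(C)[C@H]1[C@@H]3O[Si](C)(C)C(C)(C)C | intermediate
29 | CNP0421185.1: (1S,5R,6S,8S,9S,10S,11S,13S); 1α-OAc, 6β-OH, 11β-OH, C7–O–C20 lactone, cyclopentane C5–C6–C8–C9–C10, methyl acrylate at C13 | C=C(C(=O)OC)[C@@H]1C[C@H](O)[C@@H]2[C@]3(C1)C(=O)OC[C@]21[C@@H](OC(C)=O)CCC(C)(C)[C@H]1[C@@H]3O | target

**Count and risks**

Total step count: 22 (2 to enone 4, 4 to enol silane 10, 16 from the union to the target). Longest linear sequence: 20 steps (5 → 29).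

Steps most likely to fail:

1. Step 21 (Proposed new method). The Lewis acid may open the C7–O–C20 bridge, which returns the hydroxy enone on work-up, faster than the Prins closure at the hindered C9. Alternatively the aldehyde may attack the β face, or the ring oxygen may take part in place of C6. The fallback closes ring C first under thermodynamic control of C9 and then contracts ring B by a quasi-Favorskii rearrangement. From 27, the ketal is hydrolysed with PPTS in wet acetone to the hydroxy-enone aldehyde F1. Photocatalytic hydroacylation with (n-Bu4N)4[W10O32] at 390 nm in MeCN should add the acyl radical from the aldehyde to C9 of the enone. DBU then equilibrates C8 and C9, which are α to the C7 and C11 carbonyls, to the trans–anti–trans fusion and should give the tricyclic 7,11-diketone F2, whose C7 carbonyl is masked as the 7,20-hemiketal. NaBH4 in MeOH at −40 °C should reduce the C11 ketone by axial attack to the tricyclic 11β-hydroxy-7-ketone F3. Bromination of the keto tautomer at C8 with PhNMe3Br3 in THF at 0 °C should give the 8-bromo-11β-hydroxy-7-ketone F4. AgOTf with 2,6-di-tert-butylpyridine in DCM at 0 °C then triggers the silver-assisted quasi-Favorskii (semibenzilic) shift of C6 from the hemiketal carbon to C8, and the route is rejoined at 28.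

2. Step 19. The ketalisation of the hindered, conjugated, α-silyloxy ketone may stop at an unfavourable equilibrium. The secondary silyl ether or the acetate may also be lost by methanolysis, or the acetyl group may wander from C1–O to the freed C20–O, during the long exposure to acid. The fallback makes the ketal under kinetic, aprotic silyl-transfer conditions and closes the bridge afterwards. From 25, MeOSiMe3 with catalytic Me3SiOTf in DCM at −78 °C should give the C7 dimethyl ketal F5. Brief treatment with PPTS in MeOH at 0 °C then cleaves the two primary silyl ethers and lets C20–OH displace one methoxy group (transketalisation), which returns the route at 26.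

3. Step 7. Addition at the neopentylic β-carbon may be sluggish and the facial selectivity under catalyst control poor. The fallback replaces catalyst control by a covalent auxiliary. From 2, transesterification with (−)-8-phenylmenthol (DMAP, PhMe, reflux) gives the auxiliary β-keto ester F6. Selenenylation and oxidation as in step 2, through the auxiliary selenide F7, give the auxiliary enone F8, in which the aryl group covers one face of C5. Mukaiyama–Michael addition of 10 with TiCl4 in DCM at −78 °C gives the auxiliary adduct F9, and alkylation as in step 8 gives the auxiliary benzyloxymethyl compound F10. Reduction with LiAlH4 as in step 9 releases the auxiliary and returns the route at 13.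

Further compounds
F1 | step 21 | hydroxy-enone aldehyde (25 with free C20–OH and C11 = CHO) | OC[C@]12C=C(C[C@@H](CC=O)C(=C)C(=O)OC)C(=O)[C@@H](O[Si](C)(C)C(C)(C)C)[C@@H]1C(C)(C)CC[C@@H]2OC(C)=O
F2 | step 21 | tricyclic 7,11-diketone (8α-H, 9β-H; keto form of the 7,20-hemiketal) | C=C(C(=O)OC)[C@@H]1CC(=O)[C@@H]2[C@@H](C1)C(=O)[C@@H](O[Si](C)(C)C(C)(C)C)[C@@H]1C(C)(C)CC[C@H](OC(C)=O)[C@]12CO
F3 | step 21 | tricyclic 11β-hydroxy-7-ketone (keto form of the 7,20-hemiketal) | C=C(C(=O)OC)[C@@H]1C[C@H](O)[C@@H]2[C@@H](C1)C(=O)[C@@H](O[Si](C)(C)C(C)(C)C)[C@@H]1C(C)(C)CC[C@H](OC(C)=O)[C@]12CO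
F4 | step 21 | 8-bromo-11β-hydroxy-7-ketone (C8 configuration open) | C=C(C(=O)OC)[C@@H]1C[C@H](O)[C@@H]2C(Br)(C1)C(=O)[C@@H](O[Si](C)(C)C(C)(C)C)[C@@H]1C(C)(C)CC[C@H](OC(C)=O)[C@]12CO
F5 | step 19 | C7 dimethyl ketal of 25 | CC(C)(C)[Si](C)(C)OC[C@]12C=C(C[C@@H](CCO[Si](C)(C)C(C)(C)C)C(=C)C(=O)OC)C(OC)(OC)[C@@H](O[Si](C)(C)C(C)(C)C)[C@@H]1C(C)(C)CC[C@@H]2OC(C)=O
F6 | step 7 | (−)-8-phenylmenthyl 5,5-dimethyl-2-oxocyclohexane-1-carboxylate | CC(C)(c1ccccc1)[C@@H]1CC[C@@H](C)C[C@H]1OC(=O)C1CC(C)(C)CCC1=O
F7 | step 7 | (−)-8-phenylmenthyl 5,5-dimethyl-2-oxo-1-(phenylselanyl)cyclohexane-1-carboxylate | CC(C)(c1ccccc1)[C@@H]1CC[C@@H](C)C[C@H]1OC(=O)C1([Se]c2ccccc2)CC(C)(C)CCC1=O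
F8 | step 7 | (−)-8-phenylmenthyl 3,3-dimethyl-6-oxocyclohex-1-ene-1-carboxylate | CC(C)(c1ccccc1)[C@@H]1CC[C@@H](C)C[C@H]1OC(=O)C1=CC(C)(C)CCC1=O
F9 | step 7 | 8-phenylmenthyl ester analogue of 11 | CC(C)(c1ccccc1)[C@@H]1CC[C@@H](C)C[C@H]1OC(=O)C1C(=O)CCC(C)(C)[C@H]1CC(=O)CC[C@@H](CCO[Si](C)(C)C(C)(C)C)C(C)=C
F10 | step 7 | 8-phenylmenthyl ester analogue of 12 | CC(C)(c1ccccc1)[C@@H]1CC[C@@H](C)C[C@H]1OC(=O)[C@@]1(COCc2ccccc2)C(=O)CCC(C)(C)[C@H]1CC(=O)CC[C@@H](CCO[Si](C)(C)C(C)(C)C)C(C)=C
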